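**Plan**

- Numbering used here: C7 = carbinol carbon, C8 = ring CH that bears C7, C9 = lactone OCH2, C8' = ring CH that bears the benzyl CH2 (C7'), C9' = lactone C=O. The target is (7R,8R,8'R).
- Retrosynthesis: remove the two O-benzyl groups; equilibrate C8'; open the lactone at C9'–O; trace C9–O back to C9–Si; then cut C9–C8 and C9'–C8' together, giving the (bromomethyl)dimethylsilyl ether of an (R,E)-1,4-diarylbut-2-en-1-ol plus CO; finally cut C7–C8 into O-benzylvanillin and a 3-arylpropyne.
- Forward: the chain is joined by an alkenylzinc addition to the aldehyde. The radical step closes a temporary 1-oxa-2-silacyclopentane (O7–Si–C9–C8–C7), which is later opened by C–Si oxidation. The lactone ring closes last.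
- Enabling feature: O7 is allylic to the C8=C8' double bond, so a silicon-bound CH2 radical reaches C8 through a five-membered ring. Because C9 and C9' sit on the neighbouring carbons C8 and C8', the radical left on C8' is exactly where CO has to add.
- Stereochemistry: C7 from the ligand-controlled alkenylzinc addition; C8 from C7 in the ring closure (trans on the silacycle); C8' by equilibration to the trans lactone.

Key step: step 5

Remark: both phenols are carried as benzyl ethers to the end, because a free 4-hydroxybenzylic alcohol ionises easily under acid or base.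

**Step 1**
Reactants: 1 [4-(benzyloxy)-3-methoxyphenyl]methanol
Product: 2 1-(benzyloxy)-4-(bromomethyl)-2-methoxybenzene
Conditions: PBr3 (0.4 equiv), Et2O, 0 °C; used at once
Reagents that add atoms: phosphorus tribromide, BrP(Br)Br
Why: Bromide substitution of the phosphite ester of an electron-rich benzylic alcohol (PBr3 bromination) is fast at 0 °C, and the aryl benzyl ether is inert to these cold, non-aqueous conditions.

**Step 2**
Reactants: 2 1-(benzyloxy)-4-(bromomethyl)-2-methoxybenzene
Product: 3 1-(benzyloxy)-2-methoxy-4-(prop-2-yn-1-yl)benzene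
Conditions: HC≡CMgBr (1.5 equiv), CuBr·SMe2 (5 mol%), THF, 0 °C to rt
Reagents that add atoms: ethynylmagnesium bromide, C#C[Mg]Br
Why: Copper-catalysed sp3–sp cross-coupling of a reactive benzylic bromide with an alkynyl Grignard reagent installs the propargyl unit, and the mild temperature should keep the benzylic alkyne from isomerising to the allene.

**Step 3**
Reactants: 3 1-(benzyloxy)-2-methoxy-4-(prop-2-yn-1-yl)benzene; 4 4-(benzyloxy)-3-methoxybenzaldehyde
Product: 7 (1R,2E)-1,4-bis[4-(benzyloxy)-3-methoxyphenyl]but-2-en-1-ol, via alkenyldicyclohexylborane 5 (not isolated), via alkenylmethylzinc 6 (not isolated)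
Conditions: BH3·SMe2, cyclohexene (2 equiv), hexane, 0 °C; 3, 0 °C to rt; Me2Zn, PhMe, −78 °C; (+)-MIB [(2R)-3-exo-morpholinoisoborneol, 4 mol%]; 4, −20 to 0 °C; H2O; Et3N-washed silica
Reagents that add atoms: none
Why: Syn anti-Markovnikov hydroboration gives the (E)-alkenylborane, boron-to-zinc exchange gives the alkenylzinc, and the amino-alcohol zinc catalyst (catalytic enantioselective alkenylzinc addition to an aldehyde) should deliver the alkenyl group to the Re face of 4 and so set C7 as R, since the enantiomeric ligand series gives S carbinols from aryl aldehydes by Si-face delivery.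

**Step 4**
Reactants: 7 (1R,2E)-1,4-bis[4-(benzyloxy)-3-methoxyphenyl]but-2-en-1-ol
Product: 8 {[(1R,2E)-1,4-bis[4-(benzyloxy)-3-methoxyphenyl]but-2-en-1-yl]oxy}(bromomethyl)dimethylsilane
Conditions: ClSiMe2CH2Br (1.2 equiv), Et3N (1.5 equiv), DMAP (5 mol%), CH2Cl2, 0 °C; filtered through a short basic alumina pad and used directly
Reagents that add atoms: (bromomethyl)chlorodimethylsilane, C[Si](C)(Cl)CBr
Why: Base-mediated silylation of the secondary alcohol installs the temporary silicon tether that carries the future C9 as CH2Br, and the basic medium avoids ionisation of the doubly activated carbinol so that C7 is untouched.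

**Step 5**
Reactants: 8 {[(1R,2E)-1,4-bis[4-(benzyloxy)-3-methoxyphenyl]but-2-en-1-yl]oxy}(bromomethyl)dimethylsilane
Product: 9 3-[4-(benzyloxy)-3-methoxyphenyl]-2-{(4S,5R)-5-[4-(benzyloxy)-3-methoxyphenyl]-2,2-dimethyl-1,2-oxasilolan-4-yl}propanal (both C-2 epimers; the 4S descriptor reflects the silicon priority and is the 8R geometry of the target)
Conditions: CO (30 atm), (Me3Si)3SiH (1.3 equiv), AIBN (0.2 equiv), PhH (0.01 M), 80 °C, autoclave
Reagents that add atoms: carbon monoxide, [C-]#[O+]
Why: Proposed new method: bromine abstraction by (Me3Si)3Si• gives the silicon-bound CH2 radical, which adds to the proximal alkene carbon C8; the secondary C8' radical so formed captures CO and the acyl radical takes hydrogen from the silane, so that C9–C8 and C9'–C8' form in one chain sequence. The closest known reaction types are the 5-exo cyclisation of (bromomethyl)dimethylsilyl ethers of allylic alcohols and the tandem radical cyclisation–formylation of alkenyl halides under CO; their combination on a silicon tether is the new element. The 1-oxa-2-silacyclopentane ring closes in the 5-exo-trig mode. The new ring stereocenter C8 is controlled by the C7 carbinol center through a chair-like transition state with the aryl group pseudo-equatorial, which should place the aryl group and the side chain trans on the ring (the 7R,8R relation of the target), whereas the new C8' center is not controlled and is set later by equilibration. The step needs 5-exo over 6-endo closure, which the substituent on the distal alkene carbon secures, and it needs ring closure before CO capture but CO capture before hydrogen transfer, which the intramolecular closure, the moderate CO pressure, the high dilution and the slow hydrogen donor (Me3Si)3SiH should secure.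

**Step 6**
Reactants: 9 3-[4-(benzyloxy)-3-methoxyphenyl]-2-{(4S,5R)-5-[4-(benzyloxy)-3-methoxyphenyl]-2,2-dimethyl-1,2-oxasilolan-4-yl}propanal
Product: 10 3-[4-(benzyloxy)-3-methoxyphenyl]-2-{(4S,5R)-5-[4-(benzyloxy)-3-methoxyphenyl]-2,2-dimethyl-1,2-oxasilolan-4-yl}propanoic acid (both C-2 epimers)
Conditions: NaClO2, NaH2PO4, 2-methyl-2-butene (excess), t-BuOH/H2O, 0 °C to rt; crude acid carried on
Reagents that add atoms: sodium chlorite, [Na+].[O-]Cl=O
Why: Pinnick oxidation takes the aldehyde to the acid while the alkene scavenger protects the electron-rich arenes from HOCl, and any partial hydrolysis of the Si–O bond is harmless because step 7 only needs the C–Si bond.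

**Step 7**
Reactants: 10 3-[4-(benzyloxy)-3-methoxyphenyl]-2-{(4S,5R)-5-[4-(benzyloxy)-3-methoxyphenyl]-2,2-dimethyl-1,2-oxasilolan-4-yl}propanoic acid
Product: 12 (4R)-3-[4-(benzyloxy)-3-methoxybenzyl]-4-{(R)-[4-(benzyloxy)-3-methoxyphenyl](hydroxy)methyl}dihydrofuran-2(3H)-one (both C-3 epimers), via dihydroxy acid 11 (not isolated)
Conditions: 30% H2O2, KF, KHCO3, THF/MeOH (1:1), rt to 40 °C; Na2S2O3; then aq. citric acid to pH 3, EtOAc, rt
Reagents that add atoms: hydrogen peroxide, OO
Why: Tamao–Fleming oxidation of the C9–Si bond unveils the primary C9 alcohol and frees O7, and on mild acidification the γ-hydroxy acid should lactonise through the unhindered primary hydroxyl, since closure through O7 would force the aryl and CH2OH groups cis on the ring; C7 and C8 are not affected.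

**Step 8**
Reactants: 12 (4R)-3-[4-(benzyloxy)-3-methoxybenzyl]-4-{(R)-[4-(benzyloxy)-3-methoxyphenyl](hydroxy)methyl}dihydrofuran-2(3H)-one (epimer mixture)
Product: 13 (3R,4R)-3-[4-(benzyloxy)-3-methoxybenzyl]-4-{(R)-[4-(benzyloxy)-3-methoxyphenyl](hydroxy)methyl}dihydrofuran-2(3H)-one
Conditions: DBU (1 equiv), PhMe, 80 °C
Reagents that add atoms: none
Why: Base-mediated epimerisation through the lactone enolate puts C8' under thermodynamic control, and a 3,4-disubstituted γ-butyrolactone is more stable with its substituents trans, which is the 8'R configuration; the protected phenols exclude quinone methide pathways at C7.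

**Step 9**
Reactants: 13 (3R,4R)-3-[4-(benzyloxy)-3-methoxybenzyl]-4-{(R)-[4-(benzyloxy)-3-methoxyphenyl](hydroxy)methyl}dihydrofuran-2(3H)-one
Product: 14 (3R,4R)-4-[(R)-hydroxy(4-hydroxy-3-methoxyphenyl)methyl]-3-(4-hydroxy-3-methoxybenzyl)dihydrofuran-2(3H)-one (allo-hydroxymatairesinol)
Conditions: H2 (1 atm), Pd/C (10 wt%), EtOAc, rt, stopped at full conversion
Reagents that add atoms: none
Why: Hydrogenolysis of the two aryl benzyl ethers over Pd/C under neutral conditions should be much faster than cleavage of the secondary benzylic C7–O bond, which needs acid or heat, and no stereocenter is touched.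

**Compound list**

1 | [4-(benzyloxy)-3-methoxyphenyl]methanol | OCc1ccc(OCc2ccccc2)c(OC)c1 | starting material
2 | 1-(benzyloxy)-4-(bromomethyl)-2-methoxybenzene | BrCc1ccc(OCc2ccccc2)c(OC)c1 | intermediate
3 | 1-(benzyloxy)-2-methoxy-4-(prop-2-yn-1-yl)benzene | C#CCc1ccc(OCc2ccccc2)c(OC)c1 | intermediate
4 | 4-(benzyloxy)-3-methoxybenzaldehyde | O=Cc1ccc(OCc2ccccc2)c(OC)c1 | starting material
5 | (E)-{3-[4-(benzyloxy)-3-methoxyphenyl]prop-1-en-1-yl}dicyclohexylborane | COc1cc(C/C=C/B(C2CCCCC2)C2CCCCC2)ccc1OCc1ccccc1 | intermediate (not isolated)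
6 | (E)-{3-[4-(benzyloxy)-3-methoxyphenyl]prop-1-en-1-yl}(methyl)zinc | COc1cc(C/C=C/[Zn]C)ccc1OCc1ccccc1 | intermediate (not isolated)
7 | (1R,2E)-1,4-bis[4-(benzyloxy)-3-methoxyphenyl]but-2-en-1-ol | COc1cc(C/C=C/[C@@H](O)c2ccc(OCc3ccccc3)c(OC)c2)ccc1OCc1ccccc1 | intermediate
8 | {[(1R,2E)-1,4-bis[4-(benzyloxy)-3-methoxyphenyl]but-2-en-1-yl]oxy}(bromomethyl)dimethylsilane | COc1cc(C/C=C/[C@@H](O[Si](C)(C)CBr)c2ccc(OCc3ccccc3)c(OC)c2)ccc1OCc1ccccc1 | intermediate
9 | 3-[4-(benzyloxy)-3-methoxyphenyl]-2-{(4S,5R)-5-[4-(benzyloxy)-3-methoxyphenyl]-2,2-dimethyl-1,2-oxasilolan-4-yl}propanal, both C-2 epimers | O=CC(Cc1ccc(OCc2ccccc2)c(OC)c1)[C@@H]1C[Si](C)(C)O[C@H]1c1ccc(OCc2ccccc2)c(OC)c1 | intermediate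
10 | 3-[4-(benzyloxy)-3-methoxyphenyl]-2-{(4S,5R)-5-[4-(benzyloxy)-3-methoxyphenyl]-2,2-dimethyl-1,2-oxasilolan-4-yl}propanoic acid, both C-2 epimers | OC(=O)C(Cc1ccc(OCc2ccccc2)c(OC)c1)[C@@H]1C[Si](C)(C)O[C@H]1c1ccc(OCc2ccccc2)c(OC)c1 | intermediate
11 | (3R,4R)-2-[4-(benzyloxy)-3-methoxybenzyl]-4-[4-(benzyloxy)-3-methoxyphenyl]-4-hydroxy-3-(hydroxymethyl)butanoic acid, both C-2 epimers | OC(=O)C(Cc1ccc(OCc2ccccc2)c(OC)c1)[C@H](CO)[C@@H](O)c1ccc(OCc2ccccc2)c(OC)c1 | intermediate (not isolated)
12 | (4R)-3-[4-(benzyloxy)-3-methoxybenzyl]-4-{(R)-[4-(benzyloxy)-3-methoxyphenyl](hydroxy)methyl}dihydrofuran-2(3H)-one, both C-3 epimers | COc1cc(CC2C(=O)OC[C@@H]2[C@@H](O)c2ccc(OCc3ccccc3)c(OC)c2)ccc1OCc1ccccc1 | intermediate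
13 | (3R,4R)-3-[4-(benzyloxy)-3-methoxybenzyl]-4-{(R)-[4-(benzyloxy)-3-methoxyphenyl](hydroxy)methyl}dihydrofuran-2(3H)-one | COc1cc(C[C@H]2C(=O)OC[C@@H]2[C@@H](O)c2ccc(OCc3ccccc3)c(OC)c2)ccc1OCc1ccccc1 | intermediate
14 | (3R,4R)-4-[(R)-hydroxy(4-hydroxy-3-methoxyphenyl)methyl]-3-(4-hydroxy-3-methoxybenzyl)dihydrofuran-2(3H)-one | COc1cc(C[C@H]2C(=O)OC[C@@H]2[C@@H](O)c2ccc(O)c(OC)c2)ccc1O | target

**Totals**

Total step count: 9. Longest linear sequence: 9 steps (1 to 14); aldehyde 4 enters at step 3.

**Steps most likely to fail**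

1. Step 5 (proposed new method). The first-formed silylmethyl radical may capture CO before it cyclises, the cyclised radical may be reduced before it captures CO, or the facial selectivity of the ring closure may be modest.
 Fallback, known chemistry only, setting out from aldehyde 4 and bromide 2 and coming back at 13. The C9' carbon is put in place before the radical step and the benzyl group is added last. Enantioselective zinc alkynylation of 4 with methyl propiolate (Me2Zn, ProPhenol ligand of the series that gives Re-face delivery, PhMe) would give methyl (S)-4-[4-(benzyloxy)-3-methoxyphenyl]-4-hydroxybut-2-ynoate F1. Trans-hydroalumination and protonation with NaAlH2(OCH2CH2OMe)2 (THF, −78 °C) would give methyl (R,E)-4-[4-(benzyloxy)-3-methoxyphenyl]-4-hydroxybut-2-enoate F2. Silylation as in step 4 would give its (bromomethyl)dimethylsilyl ether F3. The established 5-exo-trig cyclisation of such a radical onto the β-carbon of an enoate (Bu3SnH, AIBN, PhH, 80 °C) would give methyl 2-{(4S,5R)-5-[4-(benzyloxy)-3-methoxyphenyl]-2,2-dimethyl-1,2-oxasilolan-4-yl}acetate F4. Tamao–Fleming oxidation with lactonisation would give (R)-4-{(R)-[4-(benzyloxy)-3-methoxyphenyl](hydroxy)methyl}dihydrofuran-2(3H)-one F5. Its dianion (LiN(SiMe3)2, 2.2 equiv, THF, −78 °C) would be alkylated by 2 anti to the C8 substituent to give 13, bypassing steps 5 to 8.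

2. Step 7. The lactone may close through the benzylic O7 hydroxyl instead of the primary C9 hydroxyl, or the acyl group may migrate between the two.
 Fallback, setting out from dihydroxy acid 11 (extracted cold at pH 4) and coming back at 12: a Mitsunobu lactonisation (PPh3, diisopropyl azodicarboxylate, THF, 0 °C). Here the less hindered primary hydroxyl is activated and displaced by the carboxylate, so the ring can only close by forming the C9–O bond (no new compound, entry F0).

3. Step 9. Hydrogenolysis may also cleave the electron-rich benzylic C7–O bond.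
 Fallback, setting out from 13 and coming back at 14: mask the carbinol before hydrogenolysis. Silylation (t-BuMe2SiCl, imidazole, DMF) would give the C7 tert-butyldimethylsilyl ether of 13 F6. Hydrogenolysis (H2, Pd/C, EtOAc) would then give the bisphenol silyl ether F7. Buffered desilylation (Bu4NF/AcOH, THF, 0 °C) would release 14.

**Further compounds**

F1 | step 5 | methyl (S)-4-[4-(benzyloxy)-3-methoxyphenyl]-4-hydroxybut-2-ynoate | COC(=O)C#C[C@@H](O)c1ccc(OCc2ccccc2)c(OC)c1
F2 | step 5 | methyl (R,E)-4-[4-(benzyloxy)-3-methoxyphenyl]-4-hydroxybut-2-enoate | COC(=O)/C=C/[C@@H](O)c1ccc(OCc2ccccc2)c(OC)c1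
F3 | step 5 | methyl (R,E)-4-[4-(benzyloxy)-3-methoxyphenyl]-4-{[(bromomethyl)dimethylsilyl]oxy}but-2-enoate | COC(=O)/C=C/[C@@H](O[Si](C)(C)CBr)c1ccc(OCc2ccccc2)c(OC)c1
F4 | step 5 | methyl 2-{(4S,5R)-5-[4-(benzyloxy)-3-methoxyphenyl]-2,2-dimethyl-1,2-oxasilolan-4-yl}acetate | COC(=O)C[C@@H]1C[Si](C)(C)O[C@H]1c1ccc(OCc2ccccc2)c(OC)c1
F5 | step 5 | (R)-4-{(R)-[4-(benzyloxy)-3-methoxyphenyl](hydroxy)methyl}dihydrofuran-2(3H)-one | C1C(=O)OC[C@@H]1[C@@H](O)c1ccc(OCc2ccccc2)c(OC)c1
F0 | step 7 | none | none
F6 | step 9 | (3R,4R)-3-[4-(benzyloxy)-3-methoxybenzyl]-4-{(R)-[4-(benzyloxy)-3-methoxyphenyl][(tert-butyldimethylsilyl)oxy]methyl}dihydrofuran-2(3H)-one | COc1cc(C[C@H]2C(=O)OC[C@@H]2[C@@H](O[Si](C)(C)C(C)(C)C)c2ccc(OCc3ccccc3)c(OC)c2)ccc1OCc1ccccc1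
F7 | step 9 | (3R,4R)-4-{(R)-[(tert-butyldimethylsilyl)oxy](4-hydroxy-3-methoxyphenyl)methyl}-3-(4-hydroxy-3-methoxybenzyl)dihydrofuran-2(3H)-one | COc1cc(C[C@H]2C(=O)OC[C@@H]2[C@@H](O[Si](C)(C)C(C)(C)C)c2ccc(O)c(OC)c2)ccc1O
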